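All runs were computed for an exercise.

Divide the two charges before you fit a single constant.

in all of them: G 0.10 M

| run | Q | remark | time |
|---|---|---|---|
| delta | 0.045 M (in portions, 2) | run made earlier; portions every 40 s |  |
| zeta | 0.18 M (in portions, 2) | run made earlier; portions every 40 s |  |
| flask | 0.0900 M (in portions, 2) | the portions of Q follow each other after 40 s, the first at the start | 20 h |

| run | time / h | G / % | E / % | L / % |
|---|---|---|---|---|
| delta | 0.833 | 55.1 | 25.3 | 9.5 |
| delta | 2.50 | 54.5 | 40.1 | 2.3 |
| delta | 5.00 | 54.6 | 43.2 | 1.0 |
| delta | 6.00 | 55.1 | 42.7 | 0.6 |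
| delta | 10.0 | 55.1 | 43.4 | 0.5 |
| delta | 12.0 | 56.2 | 44.6 | 0.3 |
| delta | 15.0 | 55.3 | 43.7 | 0.5 |
| zeta | 2.50 | 0 | 89.1 | 4.7 |
| zeta | 5.00 | 0 | 95.9 | 1.6 |
| zeta | 6.00 | 0.5 | 96.8 | 1.2 |
| zeta | 10.0 | 0.4 | 96.7 | 0.9 |
| zeta | 12.0 | 0 | 96.7 | 1.0 |
| zeta | 15.0 | 0.5 | 98.2 | 0.5 |

(each reading ± 0.5 percentage points)

1. at 20 h, what has stopped the reaction, if anything has (it is still moving / forward and back rates have come level / all of G has reacted / Q has run out first)
2. how much of the G has reacted by 20 h
3. how much E there is at 20 h, in percent of the G charged

- the reaction counts as stopped when no species that holds the G changes by six tenths of a point or more over the second half of the time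

In delta, G reads 55.3% at 15.0 h, so 44.7% of it has reacted. The charges of that run give 45.0%, so within the scatter of 0.5 percentage points one Q takes one G. In zeta, with 1.80 equivalents of Q, G reads 0.5% at 15.0 h, so G does not stall at a balance with much of it unreacted.

This flask therefore has a Q ceiling of 90.0%: the charged Q over the charged G, the share of the G that can react one for one. Here Q is the limiting reagent, with 0.0900 M charged against 0.10 M of G, less than one for one, so I expect Q to run out first.

I leave the clock out of the reckoning, because G in delta is already flat at the first reading, 0.833 h, far earlier than the 20 h asked. E in delta moves by 0.3 points from 10.0 h to 15.0 h, which is less than the scatter.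

Next comes the E share, E over the G reacted. Delta's last readings give 97.8%, so I reckon E in this flask at 88.0%.

That share is the weak link, since it rests on one pair of readings, each with its scatter. Zeta's last pair, with more E than delta's, gives 98.7% and so 88.8% of E. I commit to 88.0%, the lower of the two.

The forecast gave Q has run out first, 89.7% and 88%, in its words “Q simply runs out”. The flask gives Q has run out first, a conversion of 90.0% and 87.8% of E.

    G + Q → J + D (k = 0.321 M⁻¹ s⁻¹)
    J ⇌ L (K = 0.790, k = 0.00334 s⁻¹)
    J ⇌ E (K = 71.5, k = 4.78 × 10⁻⁴ s⁻¹)

The ceiling of 90.0% stands against that conversion with 0% of the Q left, and in this flask half of the turnover of the passing of J into E up to the 20 h asked is done by 0.722 h, far sooner than that time. In the neighbour with 0.25 M of G the ceiling is 36.0% and the delta share makes 35.2% of E; that flask gives a conversion of 36.0% and 35.1% of E, with 64.0% of its G unreacted.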